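All runs stem from a simulated flask from invented constants, and the scatter is random.

in all of them: electrophile 0.80 M
- birch: nucleophile 0.70 M; run made earlier
- cedar: nucleophile 0.89 M; run made earlier
- larch: nucleophile 0.99 M; run made earlier
- north-west: nucleophile 0.720 M; time 40 min
- south: nucleophile 1.10 M; time 40 min

| run | time / min | electrophile / % | target / % |
|---|---|---|---|
| birch | 2.50 | 55 | 43 |
| birch | 4.00 | 49 | 47 |
| birch | 8.00 | 34 | 54 |
| birch | 15.0 | 21 | 56 |
| birch | 30.0 | 17 | 46 |
| cedar | 2.50 | 42 | 50 |
| cedar | 8.00 | 25 | 60 |
| cedar | 12.0 | 17 | 61 |
| cedar | 20.0 | 8 | 56 |
| cedar | 30.0 | 5 | 49 |
| larch | 2.50 | 39 | 55 |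
| larch | 4.00 | 32 | 59 |
| larch | 8.00 | 18 | 65 |
| larch | 15.0 | 11 | 61 |
| larch | 30.0 | 4 | 51 |

(each reading ± 1.5 percentage points)

- what may be going on: electrophile + nucleophile -> acid set free + target; nucleophile + acid set free <-> protonated nucleophile; acid set free -> by-product carried off; target <-> isomer of the product; nucleophile + target -> over-reaction product

* part of the electrophile that has reacted at the end, north-west
* part of the electrophile that has reacted at the end, south
* what raising the concentration of nucleophile from its lowest to its highest value here does to the part of the electrophile that has reacted (changes below 5 percentage points count as none) (it falls / it rises / no change)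

1. I began from the nucleophile balance: the charge equals free nucleophile, plus protonated nucleophile, plus electrophile reacted, plus over-reaction product.

2. Birch looked contradictory. By 2.50 min, 0.360 M of electrophile had reacted, leaving 0.340 M of the nucleophile unreacted, yet only 6 percentage points more reacted by 4.00 min.

3. I took the binding of acid set free by nucleophile as settled. While its acid stays bound, each electrophile reacted costs 2 nucleophiles, one to react and one to hold the acid. In birch at 2.50 min that came to 0.720 M, about the 0.70 M charged, so I reckoned that little free nucleophile stood there at that time.

4. As acid is carried off, protonated nucleophile hands its nucleophile back. No term of the balance is negative, so electrophile reacted cannot pass the nucleophile charged, and the percentage reacted cannot pass [nucleophile]₀/[electrophile]₀, the ceiling 90.0% for north-west.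

5. Birch's ceiling was 87.5%, and its reading at 30.0 min was 83.0%. That gap of 4.5 points, a figure from a reading, holds over-reaction product and any nucleophile still free or protonated. Subtracting it, I reckoned about 85.5% for north-west.

6. South charged more nucleophile than electrophile, making electrophile the limiting reagent. Larch's reading at 30.0 min was 96.0%, so I expected south to come close to complete conversion and the part reacted to rise.

The forecast gave 86% (83% to 89%) for north-west and 99% (97% to 100%) for south, and said it rises, holding that “nucleophile caps conversion”.

    electrophile + nucleophile → acid set free + target (k = 0.0190 L mol⁻¹ s⁻¹)
    nucleophile + acid set free ⇌ protonated nucleophile, settled at all times (K = 79.0 L mol⁻¹)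
    acid set free → by-product carried off (k = 0.0310 s⁻¹)
    target ⇌ isomer of the product (K = 1.20, k = 4.60 × 10⁻⁴ s⁻¹)
    nucleophile + target → over-reaction product (k = 0.00130 L mol⁻¹ s⁻¹)

North-west gave 84.4% and south 99.9%; across this range the part reacted went as follows: it rises, by 15 points. At 40.0 min, north-west held 5.49% of over-reaction product, with 0.150% of its own nucleophile charge still free, and the ceiling less that product is 84.5%. For a neighbour of south charged with 1.4 M of electrophile, the ceiling is 78.6%, and less its 3.66% of over-reaction product that gives 74.9%. The computed flask gave 74.9%.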